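## Analysis of the target

The target 27 is a drimane-type sesquiterpenoid acid esterified at C6 with (2E,4E,6E)-octa-2,4,6-trienoic acid. Its core is a decalin: ring A is C1–C5 plus C10 with a gem-dimethyl C4, and ring B is C5–C10 with every carbon functionalised. The four stereocentres C5, C6, C9 and C10 are contiguous around ring B and have the configuration 5R,6R,9R,10S. The ring fusion is cis, with the C5 hydrogen and the C10 methyl on the same face (called β here). The C9 hydroxyl and the C6 acyloxy group also lie on the β face, and the C11 carboxyl is α. The sensitive groups are the C7=C8 enal (C12 formyl), the allylic trienoate at C6, and the tertiary α-hydroxy acid at C9, which sits beside the quaternary C10 and is 1,4-related to the aldehyde. The difficulties are the two adjacent fully substituted carbons C9 and C10, the cis fusion (out of reach of the usual trans-selective polyene cyclisation), the dense oxidation of ring B, and the release of the free acid at the end without harming the trienoate. The strategy rests on the fact that ring B maps atom for atom onto (S)-carvone 1. The carvone carbonyl carbon is C9, the methyl-bearing alkene carbon is C8 with C12, the alkene CH is C7, the ring CH2 is C6, the stereocentre is C5 (its isopropenyl carbon becoming C4), and the α'-CH2 is C10. Ring B and the C5 configuration therefore come from the chiral pool, and ring A needs only two alkylations at C10 and one C3–C4 bond.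

## Retrosynthetic reasoning

**Acid release and C6 ester (27 ⇒ 26 ⇒ 23 + 24).** The free acid is unmasked last, from the 4-methoxybenzyl ester 26, because that cleavage needs only acid and no nucleophile or base that could attack the trienoate or the enal. The C6–O acyl bond is cut next, giving the diol 23 and the commercial acid 24. The forward acylation only has to distinguish a secondary allylic hydroxyl from a tertiary one wedged between C8 and C10.

**C6–O bond (23 ⇒ 21 ⇒ 20).** C6 is the γ-carbon of the enal, so its oxygen can be delivered by an electrophilic oxidant to the silyl dienol ether 21 made from enal 20. Cutting here uses the enal itself as the activating group, and C5 next to C6 is expected to decide the face. The forward step must oxidise at the γ-terminus and from the β face.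

**C12 oxidation level (20 ⇒ 19).** The formyl group is traced back to the C12 methyl that carvone supplies. In 19 the methyl is the only hydrogen-bearing substituent on the more substituted alkene carbon C8, which is the position a selenium-based allylic oxidation selects.

**C9–O bond (19 ⇒ 17).** The tertiary hydroxyl is disconnected as electrophilic oxygen plus the ester enolate of 17. A direct osmium-type dihydroxylation of diene 12 would give the same array in fewer steps. It is set aside because the trisubstituted ring alkene of 12 would compete with the hindered exocyclic one. The enolate route has no regiochemical question at the alkene and uses the same facial bias (β, the face not covered by ring A).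

**C11 and its oxidation level (17 ⇒ 16 ⇒ 15 ⇒ 14 ⇒ 12 ⇒ 11).** C11 is the one carbon carvone lacks. It is added to the C9 carbonyl of 11 as a methylene group (C9=C11). A hindered boron hydride then places oxygen on the terminal carbon only, and two oxidations and an esterification lead to 17. The forward sequence has to leave the C7=C8 alkene in place throughout.

**C2 deoxygenation (11 ⇒ 8).** The C2 ketone of 8 is the price of the ring-forming step. It is the only unhindered, unconjugated carbonyl, so it can be removed through its sulfonylhydrazone while the C9 enone survives.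

**Ring A, C3–C4 bond (8 ⇒ 6).** Cutting C3–C4 turns the gem-dimethyl quaternary carbon into an isopropenyl group and C1–C3 into a 2-chloroallyl arm, which is exactly carvone with two substituents on C10. In the forward direction, protonation of the isopropenyl group creates the C4 cation and the quaternary centre at the moment the ring closes. No stereocentre is at stake in this step.

**C10 substituents (6 ⇒ 4 ⇒ 1 + 2).** Both C10 substituents are introduced by enolate alkylation of 1, first with 2 and then with a methyl electrophile. The order matters: the second electrophile enters anti to the isopropenyl group, so the methyl must come last to end up cis to the C5 hydrogen.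

## Alternatives that were turned down

Alternative 1: Ring B is cut at C5–C6 and C9–C10. Forward, the oxido-diene formed from 3-hydroxy-4-methyl-2H-pyran-2-one A1 under base would add across the alkene of 2,4,4-trimethylcyclohex-2-en-1-one A2 to give the bridged lactone A3.
- For: it is convergent and creates ring B, C5, C9, C10, the hydroxy-carbonyl array at C9 and an oxygen at C6 in one step. The C6 inversion that the lactone bridge makes necessary could be merged with the esterification by an invertive coupling with 24. On step count after the key step it is stronger than the chosen route.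
- Against: A2 is a poor dienophile, with a methyl on the α-carbon and a neopentyl β-carbon, and the cycloaddition must join two fully substituted carbons (C9–C10). Both partners are achiral, so absolute and endo/exo control would rest on a chiral catalyst with a substrate pair of this kind. The extra C1 ketone must be deleted next to the quaternary C10, and C12 still needs oxidation.
- Comparison: the chosen route needs more steps after ring formation, but its ring-forming step is a known reaction type, creates no stereocentre, and takes its absolute configuration from 1.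

Alternative 2: Ring B is cut at C8–C9. Forward, a nucleophilic phosphine catalyst would add to C7 of the enal in the monocyclic keto ester A5; the resulting enolate would attack the C9 keto group and give the bicyclic enal A4.
- For: A4 carries every ring B function at the final oxidation level and all four stereocentres, leaving only desilylation, esterification and ester cleavage. On end-game length and freedom from late oxidations this plan is clearly stronger.
- Against: β-substituted enals are sluggish acceptors in this reaction type. The electrophile is a ketone beside the quaternary C10, and the C9 configuration depends on an unproven facial preference. The zwitterionic intermediates carry a silyloxy leaving group on C6 that can be expelled. A5 needs C5, C6 and the quaternary C10 to be set one by one in a long linear sequence before the uncertain step.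
- Comparison: the chosen route reaches its key step in two steps from 1 and puts the effort after it, where each step is a standard transformation.

Alternative 3: Ring A is cut at C1–C10 and C4–C5. Forward, a Diels–Alder reaction of 4-methylpenta-1,3-diene A6 with 2,6-dimethyl-1,4-benzoquinone A7 would give the cis-fused enedione A8.
- For: two cheap achiral compounds give the cis-decalin with the quaternary C10, the C12 methyl, the C7=C8 alkene and a C6 oxygen in a single step. The early C6 oxygen is a real advantage over the chosen route, which installs it late.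
- Against: the s-cis conformer of A6 is destabilised by its inward methyl group, so the diene is unreactive, and its gem-dimethyl terminus has to form the hindered C4–C5 bond. The adduct is racemic unless an enantioselective Lewis-acid version works on this poor diene. The two carbonyls then have to be told apart, and the ring A alkene removed in the presence of the enedione. The C5 hydrogen α to the C6 ketone can epimerise and erase the cis fusion. C11 still has to be added at C9.
- Comparison: the chosen route is longer to the bicycle but fixes absolute configuration and cis fusion from 1 without a catalyst-controlled step.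

Key step: step 3

Remarks on the chemistry:
- Bicyclic compounds are named on the drimane skeleton with its usual numbering; β is the face of the C10 methyl. "5β" marks the cis ring fusion, and "9β-hydroxy" implies that C11 is α.
- The C11 acid and C12 aldehyde of 27 can close reversibly to a hydroxylactone; the open form is drawn.
- C9 of 13–17 is written as the epimer expected from β-face hydroboration. The other epimer is equally usable, since C9 is planarised in step 11.
- Acid 24 is taken as commercially available.

## Route

Step 1
Reactants: 1 (S)-carvone; 2 2,3-dichloroprop-1-ene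
Product: 4 (5S,6R)-6-(2-chloroprop-2-en-1-yl)-2-methyl-5-(prop-1-en-2-yl)cyclohex-2-en-1-one (trans isomer drawn), via lithium enolate 3 (not isolated)
Conditions: LiN(iPr)2, THF, −78 °C; then 2, DMPU, −78 → 23 °C
Reagents that add atoms: none
Why: Kinetic deprotonation at the α'-CH2 (the future C10) gives the cross-conjugated lithium enolate, which is C-alkylated by the allylic chloride (SN2 enolate alkylation); the configuration created at C10 is of no consequence because this centre is planarised again in step 2.

Step 2
Reactants: 4 (5S,6R)-6-(2-chloroprop-2-en-1-yl)-2-methyl-5-(prop-1-en-2-yl)cyclohex-2-en-1-one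
Product: 6 (5R,6S)-6-(2-chloroprop-2-en-1-yl)-2,6-dimethyl-5-(prop-1-en-2-yl)cyclohex-2-en-1-one, via lithium enolate 5 (not isolated)
Conditions: LiN(iPr)2, THF, −78 °C; then CH3I, −78 → 0 °C
Reagents that add atoms: iodomethane, CI
Why: Second kinetic enolisation at C10 and SN2 methylation; in the enolate the isopropenyl group on C5 sits pseudoaxial to avoid allylic strain with the C10 substituent, so the methyl electrophile should enter anti to it, which places the C10 methyl cis to the C5 hydrogen and the chloroallyl arm cis to the isopropenyl group; the minor C10 epimer would be removed by chromatography.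

Step 3
Reactants: 6 (5R,6S)-6-(2-chloroprop-2-en-1-yl)-2,6-dimethyl-5-(prop-1-en-2-yl)cyclohex-2-en-1-one
Product: 8 5β-11-nordrim-7-ene-2,9-dione [(4aR,8aS)-2,5,5,8a-tetramethyl-1,4,4a,5,6,7,8,8a-octahydronaphthalene-1,7-dione], via gem-chloro formate 7 (not isolated)
Conditions: HCO2H (90% aq.), 23 → 60 °C
Reagents that add atoms: formic acid, O=CO; water, O
Why: Formic acid protonates the 1,1-disubstituted isopropenyl alkene in the Markovnikov sense to the tertiary C4 cation. The CH2 terminus (C3) of the neighbouring 2-chloroallyl group attacks this cation, forming the C3–C4 bond and ring A and leaving a chlorine-stabilised cation at C2, which formate captures as 7; hydrolysis in the aqueous acid releases the C2 ketone. This is the chloro-olefin annulation, a cation–olefin cyclisation terminated by a vinyl chloride as a masked ketone. Ring A closes in a 6-endo-trig mode with respect to the vinyl chloride, the only mode that gives a stabilised cation, since attack through C2 would leave a primary cation. No stereocentre is formed, because C4 carries two methyl groups and C2 becomes a carbonyl; the cis ring fusion is carried over from C5 and C10 of 6, neither of which can epimerise in acid. The step needs chemoselective protonation of the isopropenyl group: the vinyl chloride is a much weaker base because of the inductive pull of chlorine, and O-protonation of the enone is reversible and unproductive. Aromatisation of the carvone ring is blocked by the quaternary C10, and the cis placement of cation and nucleophile on adjacent ring carbons should keep capture faster than proton loss.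

Step 4
Reactants: 8 5β-11-nordrim-7-ene-2,9-dione
Product: 9 C2 4-methylbenzenesulfonylhydrazone of 5β-11-nordrim-7-ene-2,9-dione
Conditions: TsNHNH2, MeOH, 23 °C
Reagents that add atoms: 4-methylbenzenesulfonohydrazide, Cc1ccc(cc1)S(=O)(=O)NN
Why: Hydrazone condensation; the saturated C2 ketone between two CH2 groups condenses readily, whereas the C9 carbonyl is conjugated and flanked by the quaternary C10 and the methyl-bearing C8 and should not react with one equivalent at room temperature.

Step 5
Reactants: 9 C2 4-methylbenzenesulfonylhydrazone of 5β-11-nordrim-7-ene-2,9-dione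
Product: 11 5β-11-nordrim-7-en-9-one [(4aR,8aS)-2,5,5,8a-tetramethyl-1,4,4a,5,6,7,8,8a-octahydronaphthalen-1-one], via N-boryl tosylhydrazine 10 (not isolated)
Conditions: catecholborane, CHCl3, 0 → 23 °C; then NaOAc·3H2O, reflux
Reagents that add atoms: none
Why: Reduction of a tosylhydrazone with catecholborane (hydroboration of C=N, then acetate-induced loss of sulfinate and N2 from the diazene) turns C2 into CH2; the endocyclic s-trans enone is not a substrate for conjugate reduction by catecholborane and its hindered carbonyl is left alone.

Step 6
Reactants: 11 5β-11-nordrim-7-en-9-one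
Product: 12 5β-drima-7,9(11)-diene
Conditions: Ph3PCH3Br, KOtBu, toluene, 90 °C
Reagents that add atoms: methyltriphenylphosphonium bromide, C[P+](c1ccccc1)(c1ccccc1)c1ccccc1.[Br-]
Why: Wittig methylenation with the potassium-generated ylide at elevated temperature, the usual recourse for hindered ketones; the non-stabilised ylide adds 1,2 to the enone and the quaternary C10 excludes enolisation on that side.

Step 7
Reactants: 12 5β-drima-7,9(11)-diene
Product: 14 5β,9βH-drim-7-en-11-ol, via B-alkyl-9-borabicyclononane 13 (not isolated)
Conditions: 9-BBN, THF, 0 → 40 °C; then NaOH, H2O2, 0 → 23 °C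
Reagents that add atoms: hydrogen peroxide, OO
Why: Hydroboration–oxidation; the bulky dialkylborane adds to the exocyclic 1,1-disubstituted alkene far faster than to the trisubstituted ring alkene and places boron on the terminal C11, and oxidation with retention gives the primary alcohol; hydrogen is expected on C9 from the β face, but this centre is planarised in step 11.

Step 8
Reactants: 14 5β,9βH-drim-7-en-11-ol
Product: 15 5β,9βH-drim-7-en-11-al
Conditions: Dess–Martin periodinane, NaHCO3, CH2Cl2, 0 → 23 °C
Reagents that add atoms: none
Why: Dess–Martin oxidation of a primary alcohol under buffered, neutral conditions should keep the β,γ-unsaturated aldehyde from moving its alkene into conjugation.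

Step 9
Reactants: 15 5β,9βH-drim-7-en-11-al
Product: 16 5β,9βH-drim-7-en-11-oic acid
Conditions: NaClO2, NaH2PO4, 2-methylbut-2-ene, tBuOH–H2O, 0 → 23 °C
Reagents that add atoms: sodium chlorite, [Na+].[O-]Cl=O
Why: Pinnick oxidation converts the hindered aldehyde into the acid without touching the ring alkene, since the scavenger alkene consumes the hypochlorous acid.

Step 10
Reactants: 16 5β,9βH-drim-7-en-11-oic acid
Product: 17 4-methoxybenzyl 5β,9βH-drim-7-en-11-oate
Conditions: 4-MeOC6H4CH2Cl, K2CO3, DMF, 23 °C
Reagents that add atoms: 4-methoxybenzyl chloride, COc1ccc(CCl)cc1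
Why: SN2 O-alkylation of the carboxylate; the 4-methoxybenzyl ester withstands the strong base and the oxidants that follow and can be removed at the end by acid alone.

Step 11
Reactants: 17 4-methoxybenzyl 5β,9βH-drim-7-en-11-oate
Product: 19 4-methoxybenzyl 9β-hydroxy-5β-drim-7-en-11-oate, via potassium dienolate 18 (not isolated)
Conditions: KN(SiMe3)2, THF, −78 °C; then 2-(phenylsulfonyl)-3-phenyloxaziridine, −78 °C; AcOH
Reagents that add atoms: 2-(phenylsulfonyl)-3-phenyloxaziridine, O=S(=O)(c1ccccc1)N1OC1c1ccccc1
Why: α-Hydroxylation of an ester enolate with an N-sulfonyloxaziridine (Davis oxidation); deprotonation of the doubly activated C9–H gives the metal dienolate, which takes up electrophilic oxygen at the α-carbon C9 and not at C7; oxygen is expected on the β face because ring A folds under the α face of ring B in the cis-fused bicycle, which sets the 9β-hydroxyl with C11 α.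

Step 12
Reactants: 19 4-methoxybenzyl 9β-hydroxy-5β-drim-7-en-11-oate
Product: 20 4-methoxybenzyl 9β-hydroxy-12-oxo-5β-drim-7-en-11-oate
Conditions: SeO2, 1,4-dioxane (wet), 80 °C
Reagents that add atoms: selenium dioxide, O=[Se]=O
Why: Selenium dioxide allylic oxidation (ene reaction, then [2,3]-sigmatropic shift) attacks the substituent on the more substituted alkene carbon C8, and the C12 methyl is the only one with hydrogen since C9 is fully substituted; with stoichiometric oxidant the sequence should run through to the conjugated aldehyde.

Step 13
Reactants: 20 4-methoxybenzyl 9β-hydroxy-12-oxo-5β-drim-7-en-11-oate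
Product: 21 4-methoxybenzyl 9β,12-bis(trimethylsilyloxy)-5β-drima-6,8(12)-dien-11-oate
Conditions: Me3SiOTf, Et3N, CH2Cl2, −78 → 0 °C
Reagents that add atoms: trimethylsilyl trifluoromethanesulfonate, C[Si](C)(C)OS(=O)(=O)C(F)(F)F
Why: Soft enolisation of the enal with silyl triflate and amine removes the only available γ-hydrogen (at C6) and gives the 1-silyloxy diene, while the excess reagent caps the tertiary C9 hydroxyl as its silyl ether.

Step 14
Reactants: 21 4-methoxybenzyl 9β,12-bis(trimethylsilyloxy)-5β-drima-6,8(12)-dien-11-oate
Product: 23 4-methoxybenzyl 6β,9β-dihydroxy-12-oxo-5β-drim-7-en-11-oate, via 6β,7β-epoxy silyl enol ether 22 (not isolated)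
Conditions: dimethyldioxirane, acetone–CH2Cl2, −78 → −40 °C; then 1 M HCl, THF, 0 °C
Reagents that add atoms: dimethyldioxirane, CC1(C)OO1
Why: Vinylogous Rubottom oxidation; the silyl dienol ether should react with the dioxirane at its unsubstituted γ,δ-alkene (C6=C7) and not at the fully substituted C8, from the β face because the C4 gem-dimethyl carbon on the adjacent C5 and the rest of ring A screen the α face; dilute acid opens the silyloxy epoxide to the γ-hydroxy enal and cleaves both trimethylsilyl ethers, which sets the 6β-hydroxyl.

Step 15
Reactants: 23 4-methoxybenzyl 6β,9β-dihydroxy-12-oxo-5β-drim-7-en-11-oate; 24 (2E,4E,6E)-octa-2,4,6-trienoic acid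
Product: 26 4-methoxybenzyl 9β-hydroxy-6β-[(2E,4E,6E)-octa-2,4,6-trienoyloxy]-12-oxo-5β-drim-7-en-11-oate, via mixed anhydride 25 (not isolated)
Conditions: 24, 2,4,6-Cl3C6H2COCl, Et3N, toluene, 23 °C; then 23, DMAP, 23 °C
Reagents that add atoms: none
Why: Yamaguchi esterification through the mixed anhydride; the secondary allylic C6 hydroxyl is acylated with retention of configuration while the tertiary C9 hydroxyl between two fully substituted carbons should not react, and the mild conditions leave the triene geometry intact.

Step 16
Reactants: 26 4-methoxybenzyl 9β-hydroxy-6β-[(2E,4E,6E)-octa-2,4,6-trienoyloxy]-12-oxo-5β-drim-7-en-11-oate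
Product: 27 9β-hydroxy-6β-[(2E,4E,6E)-octa-2,4,6-trienoyloxy]-12-oxo-5β-drim-7-en-11-oic acid [(1R,4R,4aR,8aS)-2-formyl-1-hydroxy-5,5,8a-trimethyl-4-{[(2E,4E,6E)-octa-2,4,6-trienoyl]oxy}-1,4,4a,5,6,7,8,8a-octahydronaphthalene-1-carboxylic acid]
Conditions: CF3CO2H, anisole, CH2Cl2, 0 °C
Reagents that add atoms: none
Why: Acidolysis of the 4-methoxybenzyl ester (SN1 loss of the benzylic cation, trapped by anisole) frees the C11 acid without base or nucleophile; the C6 allylic ester and the C9 tertiary alcohol should not ionise because the cations would be destabilised by the enal and by the carboxyl group.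

## Compound list

1 | (S)-carvone | CC1=CC[C@@H](CC1=O)C(C)=C | starting material
2 | 2,3-dichloroprop-1-ene | ClCC(Cl)=C | starting material
3 | lithium enolate of 1 (kinetic, cross-conjugated) | C1C=C(C)C([O-])=C[C@H]1C(C)=C.[Li+] | intermediate
4 | (5S,6R)-6-(2-chloroprop-2-en-1-yl)-2-methyl-5-(prop-1-en-2-yl)cyclohex-2-en-1-one (trans isomer drawn) | C1C=C(C)C(=O)[C@H](CC(Cl)=C)[C@H]1C(C)=C | intermediate
5 | lithium enolate of 4 | C1C=C(C)C([O-])=C(CC(Cl)=C)[C@H]1C(C)=C.[Li+] | intermediate
6 | (5R,6S)-6-(2-chloroprop-2-en-1-yl)-2,6-dimethyl-5-(prop-1-en-2-yl)cyclohex-2-en-1-one | C1C=C(C)C(=O)[C@@](C)(CC(Cl)=C)[C@H]1C(C)=C | intermediate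
7 | 2-chloro-2-formyloxy-5β-11-nordrim-7-en-9-one (C2 epimers) | C1C=C(C)C(=O)[C@@]2(C)CC(Cl)(OC=O)CC(C)(C)[C@@H]12 | intermediate
8 | 5β-11-nordrim-7-ene-2,9-dione, (4aR,8aS) | C1C=C(C)C(=O)[C@@]2(C)CC(=O)CC(C)(C)[C@@H]12 | intermediate
9 | C2 4-methylbenzenesulfonylhydrazone of 8 | C1C=C(C)C(=O)[C@@]2(C)CC(=NNS(=O)(=O)c3ccc(C)cc3)CC(C)(C)[C@@H]12 | intermediate
10 | N-(1,3,2-benzodioxaborol-2-yl)-N'-tosylhydrazine at C2 (C2 epimers) | C1C=C(C)C(=O)[C@@]2(C)CC(N(B3Oc4ccccc4O3)NS(=O)(=O)c5ccc(C)cc5)CC(C)(C)[C@@H]12 | intermediate
11 | 5β-11-nordrim-7-en-9-one, (4aR,8aS) | C1C=C(C)C(=O)[C@@]2(C)CCCC(C)(C)[C@@H]12 | intermediate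
12 | 5β-drima-7,9(11)-diene | C1C=C(C)C(=C)[C@@]2(C)CCCC(C)(C)[C@@H]12 | intermediate
13 | B-(5β,9βH-drim-7-en-11-yl)-9-borabicyclo[3.3.1]nonane | C1C=C(C)[C@@H](CB3C4CCCC3CCC4)[C@@]2(C)CCCC(C)(C)[C@@H]12 | intermediate
14 | 5β,9βH-drim-7-en-11-ol | C1C=C(C)[C@@H](CO)[C@@]2(C)CCCC(C)(C)[C@@H]12 | intermediate
15 | 5β,9βH-drim-7-en-11-al | C1C=C(C)[C@@H](C=O)[C@@]2(C)CCCC(C)(C)[C@@H]12 | intermediate
16 | 5β,9βH-drim-7-en-11-oic acid | C1C=C(C)[C@@H](C(=O)O)[C@@]2(C)CCCC(C)(C)[C@@H]12 | intermediate
17 | 4-methoxybenzyl 5β,9βH-drim-7-en-11-oate | C1C=C(C)[C@@H](C(=O)OCc3ccc(OC)cc3)[C@@]2(C)CCCC(C)(C)[C@@H]12 | intermediate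
18 | potassium dienolate of 17 | C1C=C(C)C(=C([O-])OCc3ccc(OC)cc3)[C@@]2(C)CCCC(C)(C)[C@@H]12.[K+] | intermediate
19 | 4-methoxybenzyl 9β-hydroxy-5β-drim-7-en-11-oate | C1C=C(C)[C@@](O)(C(=O)OCc3ccc(OC)cc3)[C@@]2(C)CCCC(C)(C)[C@@H]12 | intermediate
20 | 4-methoxybenzyl 9β-hydroxy-12-oxo-5β-drim-7-en-11-oate | C1C=C(C=O)[C@@](O)(C(=O)OCc3ccc(OC)cc3)[C@@]2(C)CCCC(C)(C)[C@@H]12 | intermediate
21 | 4-methoxybenzyl 9β,12-bis(trimethylsilyloxy)-5β-drima-6,8(12)-dien-11-oate | C1=CC(=CO[Si](C)(C)C)[C@@](O[Si](C)(C)C)(C(=O)OCc3ccc(OC)cc3)[C@@]2(C)CCCC(C)(C)[C@@H]12 | intermediate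
22 | 6β,7β-epoxide of 21 | [C@@H]1(O3)[C@H]3C(=CO[Si](C)(C)C)[C@@](O[Si](C)(C)C)(C(=O)OCc4ccc(OC)cc4)[C@@]2(C)CCCC(C)(C)[C@@H]12 | intermediate
23 | 4-methoxybenzyl 6β,9β-dihydroxy-12-oxo-5β-drim-7-en-11-oate | O[C@@H]1C=C(C=O)[C@@](O)(C(=O)OCc3ccc(OC)cc3)[C@@]2(C)CCCC(C)(C)[C@@H]12 | intermediate
24 | (2E,4E,6E)-octa-2,4,6-trienoic acid | C/C=C/C=C/C=C/C(=O)O | starting material
25 | (2E,4E,6E)-octa-2,4,6-trienoic 2,4,6-trichlorobenzoic anhydride | C/C=C/C=C/C=C/C(=O)OC(=O)c1c(Cl)cc(Cl)cc1Cl | intermediate
26 | 4-methoxybenzyl 9β-hydroxy-6β-[(2E,4E,6E)-octa-2,4,6-trienoyloxy]-12-oxo-5β-drim-7-en-11-oate | C/C=C/C=C/C=C/C(=O)O[C@@H]1C=C(C=O)[C@@](O)(C(=O)OCc3ccc(OC)cc3)[C@@]2(C)CCCC(C)(C)[C@@H]12 | intermediate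
27 | 9β-hydroxy-6β-[(2E,4E,6E)-octa-2,4,6-trienoyloxy]-12-oxo-5β-drim-7-en-11-oic acid, (5R,6R,9R,10S) | C/C=C/C=C/C=C/C(=O)O[C@@H]1C=C(C=O)[C@@](O)(C(=O)O)[C@@]2(C)CCCC(C)(C)[C@@H]12 | target

## Step count and least certain steps

Total step count: 16. Longest linear sequence: 16 steps (1 → 27); 2 and 24 enter as commercial components in steps 1 and 15.

**Step 3 (key step).** The C4 cation may lose a proton or take the C5 hydride before the vinyl chloride captures it, which would move the alkene into conjugation with the enone, or it may be trapped by formate without ring closure. The fallback forms the same C3–C4 bond through a radical and sets out from 1. Alkylation of the kinetic enolate of 1 with methyl 2-(bromomethyl)acrylate would give the acrylate-armed carvone F1, and methylation as in step 2 its C10-methyl derivative F2. Fe(acac)3 and PhSiH3 in ethanol (metal-hydride hydrogen-atom transfer) would turn the isopropenyl group into the tertiary C4 radical, which adds to the CH2 terminus of the acrylate and closes ring A to the C2 ester F3. Hydrolysis with LiOH gives the acid F4. Conversion to its N-hydroxypyridine-2-thione ester F5 and photolysis with tert-butyl thiol (Barton decarboxylation) would deliver 11, where the route is rejoined, bypassing 8–10.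

**Step 11.** Oxygen may be transferred to the α face of the dienolate (poor or reversed facial selectivity), or the hindered C9–H may not be fully enolised.

**Step 14.** The dioxirane may approach C6 from the α face, or oxidise the enol ether bond at C8. If oxidation of 21 gives mainly the 6α-alcohol F6, it would be coupled with 24 under Mitsunobu conditions (PPh3, diisopropyl azodicarboxylate). This inverts C6 and gives 26 directly, replacing step 15.

**Step 12.** The oxidation may stop at the allylic alcohol, which can close onto the C11 ester and so escape further oxidation. The fallback sets out from 19 and goes through that lactone on purpose. Catalytic SeO2 with tert-butyl hydroperoxide would give the alcohol, which cyclises to the 11,12-lactone F7. LiOH opens it to the lithium hydroxy carboxylate F8. 4-Methoxybenzyl chloride in DMF re-forms the ester as the 12-hydroxy ester F9, and MnO2 oxidises the allylic alcohol at once to 20.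

**Step 6.** The ylide may act as a base at C6 or fail to add to the hindered carbonyl, so that ketone is recovered or deconjugated. The fallback sets out from 11. Addition of CH3Li with CeCl3 would give the tertiary allylic alcohol F10, whose only β-hydrogens are on the new methyl group. Dehydration with the Burgess reagent then gives 12.

## Further compounds

F1 | step 3 | (5S,6R)-6-[2-(methoxycarbonyl)prop-2-en-1-yl]-2-methyl-5-(prop-1-en-2-yl)cyclohex-2-en-1-one | C1C=C(C)C(=O)[C@H](CC(=C)C(=O)OC)[C@H]1C(C)=C
F2 | step 3 | (5R,6S)-6-[2-(methoxycarbonyl)prop-2-en-1-yl]-2,6-dimethyl-5-(prop-1-en-2-yl)cyclohex-2-en-1-one | C1C=C(C)C(=O)[C@@](C)(CC(=C)C(=O)OC)[C@H]1C(C)=C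
F3 | step 3 | methyl 9-oxo-5β-11-nordrim-7-ene-2-carboxylate (C2 epimers) | C1C=C(C)C(=O)[C@@]2(C)CC(C(=O)OC)CC(C)(C)[C@@H]12
F4 | step 3 | 9-oxo-5β-11-nordrim-7-ene-2-carboxylic acid (C2 epimers) | C1C=C(C)C(=O)[C@@]2(C)CC(C(=O)O)CC(C)(C)[C@@H]12
F5 | step 3 | 2-thioxopyridin-1(2H)-yl ester of F4 | C1C=C(C)C(=O)[C@@]2(C)CC(C(=O)ON3C=CC=CC3=S)CC(C)(C)[C@@H]12
F6 | step 14 | 4-methoxybenzyl 6α,9β-dihydroxy-12-oxo-5β-drim-7-en-11-oate | O[C@H]1C=C(C=O)[C@@](O)(C(=O)OCc3ccc(OC)cc3)[C@@]2(C)CCCC(C)(C)[C@@H]12
F7 | step 12 | 9β-hydroxy-5β-drim-7-en-11,12-olide | C1C=C3COC(=O)[C@@]3(O)[C@@]2(C)CCCC(C)(C)[C@@H]12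
F8 | step 12 | lithium 9β,12-dihydroxy-5β-drim-7-en-11-oate | C1C=C(CO)[C@@](O)(C(=O)[O-])[C@@]2(C)CCCC(C)(C)[C@@H]12.[Li+]
F9 | step 12 | 4-methoxybenzyl 9β,12-dihydroxy-5β-drim-7-en-11-oate | C1C=C(CO)[C@@](O)(C(=O)OCc3ccc(OC)cc3)[C@@]2(C)CCCC(C)(C)[C@@H]12
F10 | step 6 | 9-methyl-5β-11-nordrim-7-en-9-ol (9β-methyl drawn; either epimer serves) | C1C=C(C)[C@@](C)(O)[C@@]2(C)CCCC(C)(C)[C@@H]12
A1 | alternative 1 | 3-hydroxy-4-methyl-2H-pyran-2-one | O=C1OC=CC(C)=C1O
A2 | alternative 1 | 2,4,4-trimethylcyclohex-2-en-1-one | CC1=CC(C)(C)CCC1=O
A3 | alternative 1 | bridged lactone cycloadduct with C1 ketone | O1[C@H]2C=C(C)[C@@](O)(C1=O)[C@@]3(C)C(=O)CCC(C)(C)[C@@H]23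
A4 | alternative 2 | 2-(trimethylsilyl)ethyl 6β-(tert-butyldimethylsilyloxy)-9β-hydroxy-12-oxo-5β-drim-7-en-11-oate | CC(C)(C)[Si](C)(C)O[C@@H]1C=C(C=O)[C@@](O)(C(=O)OCC[Si](C)(C)C)[C@@]2(C)CCCC(C)(C)[C@@H]12
A5 | alternative 2 | monocyclic α-keto ester with the (E)-γ-silyloxy enal side chain | CC(C)(C)[Si](C)(C)O[C@H](/C=C/C=O)[C@@H]1C(C)(C)CCC[C@]1(C)C(=O)C(=O)OCC[Si](C)(C)C
A6 | alternative 3 | 4-methylpenta-1,3-diene | CC(C)=CC=C
A7 | alternative 3 | 2,6-dimethyl-1,4-benzoquinone | CC1=CC(=O)C=C(C)C1=O
A8 | alternative 3 | cis-fused enedione cycloadduct | O=C1C=C(C)C(=O)[C@@]2(C)CC=CC(C)(C)[C@@H]12
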